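The numbers in the tables stem from a simulated flask for an exercise; scatter was added.

1. In a one-step world, substrate passes straight into target by a pseudo-first-order step, so the converted fraction of the charge at time t is one minus exp(−t/τ). The charge cancels from that expression.

| flask | substrate | gas | remark | time |
|---|---|---|---|---|
| birch | 0.40 M | 8 mM (held) | run made earlier |  |
| flask | 0.20 M | 8.0 mM (held) |  | 2.5 h |

birch run (percent of the substrate charged)

| time / min | target / % |
|---|---|
| 2.50 | 1.5 |
| 4.00 | 2.7 |
| 6.00 | 4.9 |
| 10.0 | 7.8 |
| 20.0 | 14.0 |
| 30.0 | 20.6 |

(scatter of a reading: 1 percentage point)

- a species is counted by the substrate in it: one idle adduct counts as two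
- amounts and yields of target count idle adduct too
- at the start none of partner is dissolved
- steps under discussion: substrate + partner <-> intermediate A; gas <-> partner; substrate + target <-> idle adduct; substrate + partner -> target; partner + intermediate A -> side product; substrate <-> intermediate B
- in an amount of target, one idle adduct counts as one target

- amount of target in percent of the substrate charged, at 8.0 min, 40 min and 2.5 h

2. I took τ from the last birch reading, 20.6 % at 30.0 min, which gave 130 min. This one-step time is the time in which the unconverted fraction falls by the factor e. The same curve gave 7.40 % at 10.0 min, against the reading 7.8 %.

3. Two times then carried my reckoning: τ and the asked 2.5 h. Their ratio was 1.15, while the birch readings reached a ratio of 0.231, so the late point was an extrapolation.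

4. My reckoning for the flask gave 5.97 %, 26.5 % and 68.5 %.

5. The forecast gave 6 %, 27 % and 63 %: “If first order holds, halving the substrate leaves the percent curve unchanged”. Its last value stood below mine, and by its own account that point was shaded down.

6. The flask gave 8.17 %, 30.2 % and 59.3 %.

    substrate + partner ⇌ intermediate A (K = 190 /M, k = 1.10 /M/min)
    gas ⇌ partner, rate k2*(csat - [partner]) (kL = 1.00 /min)
    substrate + target ⇌ idle adduct, settled at all times (K = 5.90 /M)
    substrate + partner → target (k = 2.70 /M/min)
    partner + intermediate A → side product (k = 2.40 /M/min)
    substrate ⇌ intermediate B (K = 0.810, k = 0.0200 /min)

Put through the same formula, the flask's amounts correspond to a one-step time of 111 min at 40 min and 167 min at 2.5 h, against 130 min, so the flask stood above my curve at the first of these times and below it at the second. At 0.683 h, the flask's substrate passed into target 2.5 times as fast as into intermediate A (forward rate of the reversible step alone), and at 25.0 h the flask held target 76.7 % and side product 23.3 %.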